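**Plan** (locants C1–C15 in the text are eudesmane numbers: ring A = C1–C5, C10; ring B = C5–C10; C11 = carbinol carbon; C14 on C10; C15 on C4)

1. Retrosynthesis: the C3 ester and the C3/C4 diol go back to a C3=C4 alkene; the C6=C7 enone bond goes back to the aldol C6(OH)–C7, and that C6–C7 bond is cut.
2. Enabling feature: ring B holds the aldol triad C8(=O)–C7–C11(OH)Me2. Stored as an α,β-epoxy ketone (C7–O–C11 oxirane), its two-electron cleavage gives the C7 enolate regiospecifically and frees the C11 oxygen; the C6 aldehyde on C5 lies 1,5 to C8, so ring B can close without base.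
3. Further cuts: C7–C8 (alkenyl Grignard reagent on the C8 acyl group), C5–C6 (anti-SE2′ of a C3 allylsilane with an orthoformate), C9–C10 and C10–C14 (two enolate alkylations).
4. Forward: ring A is (R)-carvone (carvone C1→C5, C2→C4, C3→C3, C4→C2, C5→C1, C6→C10, ring methyl→C15); ring B is closed onto it in step 11; dihydroxylation and angeloylation follow.
5. Stereochemistry: the carvone isopropenyl group (on C1) directs the C10 alkylation and the C3 silylation, both anti, and is then excised; silicon relays C3 to C5 by anti-SE2′; the axial C10 methyl of the trans-fused bicycle sends OsO4 to the α face (C3, C4).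

Key step: step 11

Remark: centres that are destroyed later (future C10 in 3, C4 in 7–9, oxirane carbon C7 in 17–19, C6 and C7 in 20–21) are expected as epimer mixtures and are left undefined in the SMILES; locants inside systematic names are IUPAC locants.

Step 1
Reactants: 1 (R)-carvone
Product: 3 (5R)-2,6-dimethyl-5-(prop-1-en-2-yl)cyclohex-2-en-1-one (C6 epimers), via lithium dienolate 2 (not isolated)
Conditions: LiN(i-Pr)2 (1.1 equiv), THF, −78 °C; then MeI, −78 → −20 °C
Reagents that add atoms: iodomethane, CI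
Why: Kinetic α′-deprotonation and C-methylation of the cross-conjugated lithium dienolate (enolate alkylation) bring in C14; the new centre is re-enolised in step 2, so its configuration is immaterial.

Step 2
Reactants: 3 6-methylcarvone; 4 methyl bromoacetate
Product: 6 methyl 2-[(1S,6S)-1,3-dimethyl-2-oxo-6-(prop-1-en-2-yl)cyclohex-3-en-1-yl]acetate, via lithium enolate 5 (not isolated)
Conditions: LiN(i-Pr)2 (1.1 equiv), THF, −78 °C; then 4, DMPU, −78 → 0 °C
Reagents that add atoms: none
Why: Alkylation of the tetrasubstituted enolate (quaternary-centre-forming enolate alkylation) should occur anti to the neighbouring isopropenyl group, which sets C10 with the CH2CO2CH3 arm (C9, C8) trans to isopropenyl and C14 cis to it.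

Step 3
Reactants: 6
Product: 7 methyl 2-[(1S,4R,6S)-4-[dimethyl(phenyl)silyl]-1,3-dimethyl-2-oxo-6-(prop-1-en-2-yl)cyclohexyl]acetate (epimers at ring C3)
Conditions: PhMe2Si–Bpin (1.3 equiv), CuCl (5 mol %), 1,3-bis(2,4,6-trimethylphenyl)imidazolium chloride (5 mol %), NaOt-Bu (10 mol %), MeOH (2 equiv), THF, 0 °C → rt
Reagents that add atoms: 2-[dimethyl(phenyl)silyl]-4,4,5,5-tetramethyl-1,3,2-dioxaborolane, CC1(C)OB(OC1(C)C)[Si](C)(C)c1ccccc1
Why: Copper-catalysed conjugate silylation of the enone (boron-to-copper silyl transfer, 1,4-addition, protonation) should deliver silicon to C3 anti to the isopropenyl group, as cuprates add to carvone, so the C3–Si bond is cis to the C10 acetate arm.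

Step 4
Reactants: 7
Product: 9 methyl 2-[(1R,4R)-4-[dimethyl(phenyl)silyl]-1,3-dimethyl-2-oxocyclohexyl]acetate (epimers at ring C3), via methoxy hydroperoxide 8 (not isolated)
Conditions: O3, CH2Cl2–MeOH, −78 °C; then FeSO4·7H2O (1.2 equiv), PhSH (1.5 equiv), −78 °C → rt
Reagents that add atoms: none
Why: Dealkenylative hydrogenation: Criegee ozonolysis in methanol gives the α-methoxy hydroperoxide, divalent iron reduces it to an alkoxy radical that loses methyl acetate by β-scission, and the secondary ring radical takes hydrogen from the thiol faster than it can rearrange, so the spent control group leaves C1 as CH2 without touching C10 or C3.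

Step 5
Reactants: 9
Product: 11 methyl 2-[(1R,4R)-4-[dimethyl(phenyl)silyl]-1,3-dimethyl-2-(trifluoromethanesulfonyloxy)cyclohex-2-en-1-yl]acetate, via potassium enolate 10 (not isolated)
Conditions: KN(SiMe3)2 (1.2 equiv), THF, −78 → 0 °C; then PhNTf2, −78 °C → rt
Reagents that add atoms: N-phenylbis(trifluoromethanesulfonimide), O=S(=O)(N(c1ccccc1)S(=O)(=O)C(F)(F)F)C(F)(F)F
Why: The ketone can enolise only toward C4 (C10 is quaternary and the ester α-hydrogens are far less acidic), so O-sulfonylation of the potassium enolate gives the C4=C5 enol triflate regiospecifically (enol triflate formation) and erases the C4 epimers.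

Step 6
Reactants: 11
Product: 12 methyl 2-[(1R,4R)-4-[dimethyl(phenyl)silyl]-1,3-dimethylcyclohex-2-en-1-yl]acetate
Conditions: Pd(OAc)2 (5 mol %), PPh3 (10 mol %), HCO2H (2 equiv), n-Bu3N (3 equiv), DMF, 60 °C
Reagents that add atoms: none
Why: Palladium-catalysed formate reduction of the alkenyl triflate (oxidative addition to zerovalent palladium, formate decarboxylation, C–H reductive elimination) leaves the C4=C5 alkene and thus a cyclic allylsilane with silicon on C3.

Step 7
Reactants: 12
Product: 13 methyl 2-[(1R,2R)-2-(dimethoxymethyl)-1,3-dimethylcyclohex-3-en-1-yl]acetate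
Conditions: HC(OMe)3 (3 equiv), Me3SiOTf (0.2 equiv), CH2Cl2, −78 → −40 °C
Reagents that add atoms: trimethyl orthoformate, COC(OC)OC
Why: Hosomi–Sakurai-type anti-SE2′ substitution: the dimethoxycarbenium ion should attack C5 on the face opposite the C3–Si bond and the β-silyl cation at C4 then loses silicon to give the C3=C4 alkene, so C5 is set (C6 trans to C9, cis to C14) by relay from C3 and C6 arrives as a masked aldehyde.

Step 8
Reactants: 13; 14 2-methylprop-1-enylmagnesium bromide
Product: 16 1-[(1R,2R)-2-(dimethoxymethyl)-1,3-dimethylcyclohex-3-en-1-yl]-4-methylpent-3-en-2-one, via Weinreb amide 15 (not isolated)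
Conditions: MeNH(OMe)·HCl (1.5 equiv), i-PrMgCl (3.0 equiv), THF, −20 °C; then 14 (2 equiv), 0 °C → rt; aq. NH4Cl
Reagents that add atoms: none
Why: In situ Weinreb amide formation and Grignard addition (Weinreb ketone synthesis): the chelated tetrahedral adduct collapses only on work-up, so one alkenyl group adds and the β,β-dimethyl enone C8(=O)–C7=C11 results.

Step 9
Reactants: 16
Product: 17 2-[(1R,2R)-2-(dimethoxymethyl)-1,3-dimethylcyclohex-3-en-1-yl]-1-(3,3-dimethyloxiran-2-yl)ethan-1-one (oxirane epimers)
Conditions: H2O2 (30% aq., 3 equiv), NaOH (0.5 equiv), MeOH, 0 °C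
Reagents that add atoms: hydrogen peroxide, OO
Why: Weitz–Scheffer nucleophilic epoxidation touches only the electron-poor C7=C11 bond and not the C3=C4 alkene or the acetal; the new C7 centre is lost again in step 11, so both epimers serve.

Step 10
Reactants: 17
Product: 18 (1R,6R)-6-[2-(3,3-dimethyloxiran-2-yl)-2-oxoethyl]-2,6-dimethylcyclohex-2-ene-1-carbaldehyde (oxirane epimers)
Conditions: oxalic acid (10% aq.) on silica gel, CH2Cl2, rt; used at once
Reagents that add atoms: water, O
Why: Mild heterogeneous acetal hydrolysis with a non-nucleophilic acid should free the C6 aldehyde without opening the carbonyl-deactivated oxirane, epimerising C5 or moving the C3=C4 bond into conjugation.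

Step 11
Reactants: 18
Product: 20 (4aR,8aR)-4-hydroxy-3-(2-hydroxypropan-2-yl)-5,8a-dimethyl-3,4,4a,7,8,8a-hexahydronaphthalen-2(1H)-one (epimers at C3 and C4 of the naphthalenone), via samarium enolate 19 (not isolated)
Conditions: SmI2 (0.1 M in THF, 2.2 equiv) added slowly to 18 in THF, −78 °C; then sat. aq. NH4Cl
Reagents that add atoms: none
Why: Proposed new method: two single-electron transfers from SmI2 to the α,β-epoxy ketone (ketyl formation, cleavage of the C7–O bond, reduction of the oxygen radical) should give the samarium enolate 19 with the double bond fixed between C8 and C7 and the C11 oxygen as its alkoxide, and this enolate adds to the C6 aldehyde held 1,5 to C8 on ring A. The closest known reactions are the SmI2 reduction of α,β-epoxy ketones to β-hydroxy ketones and the SmI2-mediated intramolecular aldol (Reformatsky-type) cyclisation of α-halo ketones onto aldehydes; merging them is reasonable because the enolate is formed without a proton source and a β-alkoxide enolate cannot undergo retro-aldol cleavage. Ring B closes in the 6-(enolendo)-exo-trig mode through a chelated chair transition state. The two new centres, C6 (carbinol) and C7, need no control because both become sp2 in step 12, while the trans ring fusion follows from the fixed C5 and C10 centres. The step needs reduction of the ketone beside an aldehyde (secured by the much faster electron transfer to an α-oxygenated ketone at −78 °C and slow addition of the reductant), enolisation toward C7 and not C9 (secured by the position of the oxirane), and retention of the epimerisable C5–H (secured by the absence of base).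

Step 12
Reactants: 20
Product: 22 (4aR,8aR)-3-(2-hydroxypropan-2-yl)-5,8a-dimethyl-4a,7,8,8a-tetrahydronaphthalen-2(1H)-one, via mesylate 21 (not isolated)
Conditions: MsCl (1.3 equiv), Et3N (4 equiv), CH2Cl2, −20 °C → rt
Reagents that add atoms: none
Why: The secondary C6 hydroxyl is sulfonylated in preference to the tertiary C11 hydroxyl and the β-mesyloxy ketone eliminates by E1cB through the C8 enolate, which places the double bond between C6 and C7 and ends any retro-aldol risk at C11.

Step 13
Reactants: 22
Product: 23 (4aR,5S,6R,8aR)-5,6-dihydroxy-3-(2-hydroxypropan-2-yl)-5,8a-dimethyl-4a,5,6,7,8,8a-hexahydronaphthalen-2(1H)-one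
Conditions: OsO4 (5 mol %), N-methylmorpholine N-oxide (1.5 equiv), MeSO2NH2 (1 equiv), acetone–H2O, rt
Reagents that add atoms: N-methylmorpholine N-oxide, C[N+]1([O-])CCOCC1; water, O
Why: Catalytic syn-dihydroxylation should select the electron-rich C3=C4 alkene over the hindered enone and approach from the α face, opposite the axial C10 methyl of the trans-fused bicycle, which sets C3 (OH α) and C4 (OH α, CH3 β).

Step 14
Reactants: 23; 24 angelic acid
Product: 26 (1S,2R,4aR,8aR)-1-hydroxy-7-(2-hydroxypropan-2-yl)-1,4a-dimethyl-6-oxo-1,2,3,4,4a,5,6,8a-octahydronaphthalen-2-yl (2Z)-2-methylbut-2-enoate, via mixed anhydride 25 (not isolated)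
Conditions: 24 (3 equiv), 2,4,6-trichlorobenzoyl chloride (3 equiv), Et3N (6 equiv), toluene, rt; then 23, toluene, 75 °C
Reagents that add atoms: none
Why: Yamaguchi-type mixed-anhydride acylation without a nucleophilic catalyst should transfer the angeloyl group to the only secondary hydroxyl (C3) without Z-to-E isomerisation, the tertiary hydroxyls at C4 and C11 being too hindered to react.

**Compound list**

1 | (R)-(−)-carvone, (5R)-2-methyl-5-(prop-1-en-2-yl)cyclohex-2-en-1-one | CC1=CC[C@H](CC1=O)C(C)=C | starting material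
2 | lithium dienolate of 1 (formed in the flask) | CC1=CC[C@H](C=C1O[Li])C(C)=C | intermediate
3 | (5R)-2,6-dimethyl-5-(prop-1-en-2-yl)cyclohex-2-en-1-one (C6 epimers) | CC1=CC[C@H](C(C)C1=O)C(C)=C | intermediate
4 | methyl bromoacetate | COC(=O)CBr | starting material
5 | lithium enolate of 3 (formed in the flask) | CC1=CC[C@H](C(C)=C1O[Li])C(C)=C | intermediate
6 | methyl 2-[(1S,6S)-1,3-dimethyl-2-oxo-6-(prop-1-en-2-yl)cyclohex-3-en-1-yl]acetate (acetate arm trans to isopropenyl) | CC1=CC[C@H]([C@](C)(CC(=O)OC)C1=O)C(C)=C | intermediate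
7 | methyl 2-[(1S,4R,6S)-4-[dimethyl(phenyl)silyl]-1,3-dimethyl-2-oxo-6-(prop-1-en-2-yl)cyclohexyl]acetate (epimers at ring C3; silyl trans to isopropenyl) | CC1C(=O)[C@@](C)(CC(=O)OC)[C@H](C(C)=C)C[C@H]1[Si](C)(C)c1ccccc1 | intermediate
8 | methyl 2-[4-[dimethyl(phenyl)silyl]-6-(1-hydroperoxy-1-methoxyethyl)-1,3-dimethyl-2-oxocyclohexyl]acetate, ring centres as in 7 (formed in the flask) | CC1C(=O)[C@@](C)(CC(=O)OC)[C@H](C(C)(OC)OO)C[C@H]1[Si](C)(C)c1ccccc1 | intermediate
9 | methyl 2-[(1R,4R)-4-[dimethyl(phenyl)silyl]-1,3-dimethyl-2-oxocyclohexyl]acetate (epimers at ring C3) | CC1C(=O)[C@@](C)(CC(=O)OC)CC[C@H]1[Si](C)(C)c1ccccc1 | intermediate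
10 | potassium enolate of 9 (formed in the flask) | CC1=C(O[K])[C@@](C)(CC(=O)OC)CC[C@H]1[Si](C)(C)c1ccccc1 | intermediate
11 | methyl 2-[(1R,4R)-4-[dimethyl(phenyl)silyl]-1,3-dimethyl-2-(trifluoromethanesulfonyloxy)cyclohex-2-en-1-yl]acetate | CC1=C(OS(=O)(=O)C(F)(F)F)[C@@](C)(CC(=O)OC)CC[C@H]1[Si](C)(C)c1ccccc1 | intermediate
12 | methyl 2-[(1R,4R)-4-[dimethyl(phenyl)silyl]-1,3-dimethylcyclohex-2-en-1-yl]acetate | CC1=C[C@@](C)(CC(=O)OC)CC[C@H]1[Si](C)(C)c1ccccc1 | intermediate
13 | methyl 2-[(1R,2R)-2-(dimethoxymethyl)-1,3-dimethylcyclohex-3-en-1-yl]acetate | COC(OC)[C@H]1C(C)=CCC[C@]1(C)CC(=O)OC | intermediate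
14 | 2-methylprop-1-enylmagnesium bromide (THF solution) | CC(C)=C[Mg]Br | starting material
15 | 2-[(1R,2R)-2-(dimethoxymethyl)-1,3-dimethylcyclohex-3-en-1-yl]-N-methoxy-N-methylacetamide (formed in the flask) | COC(OC)[C@H]1C(C)=CCC[C@]1(C)CC(=O)N(C)OC | intermediate
16 | 1-[(1R,2R)-2-(dimethoxymethyl)-1,3-dimethylcyclohex-3-en-1-yl]-4-methylpent-3-en-2-one | COC(OC)[C@H]1C(C)=CCC[C@]1(C)CC(=O)C=C(C)C | intermediate
17 | 2-[(1R,2R)-2-(dimethoxymethyl)-1,3-dimethylcyclohex-3-en-1-yl]-1-(3,3-dimethyloxiran-2-yl)ethan-1-one (oxirane epimers) | COC(OC)[C@H]1C(C)=CCC[C@]1(C)CC(=O)C1OC1(C)C | intermediate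
18 | (1R,6R)-6-[2-(3,3-dimethyloxiran-2-yl)-2-oxoethyl]-2,6-dimethylcyclohex-2-ene-1-carbaldehyde (oxirane epimers) | O=C[C@H]1C(C)=CCC[C@]1(C)CC(=O)C1OC1(C)C | intermediate
19 | samarium enolate–alkoxide of trivalent samarium from 18 (formed in the flask) | O=C[C@H]1C(C)=CCC[C@]1(C)CC(O[Sm](I)I)=CC(C)(C)O[Sm](I)I | intermediate
20 | (4aR,8aR)-4-hydroxy-3-(2-hydroxypropan-2-yl)-5,8a-dimethyl-3,4,4a,7,8,8a-hexahydronaphthalen-2(1H)-one (epimers at C3, C4) | CC1=CCC[C@]2(C)CC(=O)C(C(C)(C)O)C(O)[C@@H]12 | intermediate
21 | C4 methanesulfonate of 20 (formed in the flask) | CC1=CCC[C@]2(C)CC(=O)C(C(C)(C)O)C(OS(C)(=O)=O)[C@@H]12 | intermediate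
22 | (4aR,8aR)-3-(2-hydroxypropan-2-yl)-5,8a-dimethyl-4a,7,8,8a-tetrahydronaphthalen-2(1H)-one | CC1=CCC[C@]2(C)CC(=O)C(C(C)(C)O)=C[C@@H]12 | intermediate
23 | (4aR,5S,6R,8aR)-5,6-dihydroxy-3-(2-hydroxypropan-2-yl)-5,8a-dimethyl-4a,5,6,7,8,8a-hexahydronaphthalen-2(1H)-one (3α,4α,11-trihydroxyeudesm-6-en-8-one) | O[C@@H]1CC[C@]2(C)CC(=O)C(C(C)(C)O)=C[C@H]2[C@]1(C)O | intermediate
24 | angelic acid, (2Z)-2-methylbut-2-enoic acid | C/C=C(/C)C(=O)O | starting material
25 | (2Z)-2-methylbut-2-enoic 2,4,6-trichlorobenzoic anhydride (formed in the flask) | C/C=C(/C)C(=O)OC(=O)c1c(Cl)cc(Cl)cc1Cl | intermediate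
26 | (1S,2R,4aR,8aR)-1-hydroxy-7-(2-hydroxypropan-2-yl)-1,4a-dimethyl-6-oxo-1,2,3,4,4a,5,6,8a-octahydronaphthalen-2-yl (2Z)-2-methylbut-2-enoate (3α-angeloyloxy-4α,11-dihydroxyeudesm-6-en-8-one) | C/C=C(/C)C(=O)O[C@@H]1CC[C@]2(C)CC(=O)C(C(C)(C)O)=C[C@H]2[C@]1(C)O | target

**Step count and risks**

Total steps: 14. Longest linear sequence: 14 steps from (R)-carvone (no convergent branch; 4, 14 and 24 are bought).

Steps most likely to fail:

1. Step 11 (Proposed new method). What may go wrong: electron transfer to the aldehyde (pinacol coupling or reduction) competing with that to the epoxy ketone, or protonation of the samarium enolate before it reaches the aldehyde. Fallback by known chemistry: from 17 the epoxy ketone is reduced with SmI2 in THF–MeOH at −90 °C, with the enolate protonated on purpose, to the β-hydroxy ketone acetal F1. The acetal is cleaved as in step 10 to the keto aldehyde F2. An amine-salt catalysed intramolecular aldol condensation (dibenzylammonium trifluoroacetate, benzene, 50 °C) then closes ring B and dehydrates in one operation, returning to the route at 22.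

2. Step 7. What may go wrong: slow attack at C5 beside the quaternary C10 with protodesilylation taking over, or erosion of the anti facial course. Fallback: from 12, C6 is brought in at the alcohol oxidation level by Lewis-acid-bound formaldehyde in an ene-like closed transition state (paraformaldehyde, Me2AlCl, CH2Cl2, −78 → 0 °C), giving the hydroxymethyl ester F3. In situ formation of the hydroxy Weinreb amide F4 and addition of 14 (one further equivalent of i-PrMgCl for the hydroxyl) give the hydroxy enone F5. Alkaline H2O2 gives the hydroxy epoxy ketone F6, and Dess–Martin oxidation buffered with pyridine returns to the route at 18. This path also avoids the acidic unmasking of step 10.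

3. Step 14. What may go wrong: sluggish acylation of the hindered axial C3 hydroxyl next to the tertiary carbinol, with Z-to-E isomerisation of the acyl donor on long heating. Fallback: from 23 the C3 hydroxyl is esterified with 2-(diphenoxyphosphoryl)propanoic acid (DCC, DMAP, CH2Cl2) to the phosphonate ester F7. A Z-selective Horner–Wadsworth–Emmons reaction of this diaryl phosphonate with acetaldehyde (NaI, DBU, THF, −78 → 0 °C) then builds the angelate double bond in place and arrives at 26.

**Further compounds**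

F1 | step 11 | 1-[(1R,2R)-2-(dimethoxymethyl)-1,3-dimethylcyclohex-3-en-1-yl]-4-hydroxy-4-methylpentan-2-one | COC(OC)[C@H]1C(C)=CCC[C@]1(C)CC(=O)CC(C)(C)O
F2 | step 11 | (1R,6R)-6-(4-hydroxy-4-methyl-2-oxopentyl)-2,6-dimethylcyclohex-2-ene-1-carbaldehyde | O=C[C@H]1C(C)=CCC[C@]1(C)CC(=O)CC(C)(C)O
F3 | step 7 | methyl 2-[(1R,2R)-2-(hydroxymethyl)-1,3-dimethylcyclohex-3-en-1-yl]acetate | OC[C@H]1C(C)=CCC[C@]1(C)CC(=O)OC
F4 | step 7 | 2-[(1R,2R)-2-(hydroxymethyl)-1,3-dimethylcyclohex-3-en-1-yl]-N-methoxy-N-methylacetamide | OC[C@H]1C(C)=CCC[C@]1(C)CC(=O)N(C)OC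
F5 | step 7 | 1-[(1R,2R)-2-(hydroxymethyl)-1,3-dimethylcyclohex-3-en-1-yl]-4-methylpent-3-en-2-one | OC[C@H]1C(C)=CCC[C@]1(C)CC(=O)C=C(C)C
F6 | step 7 | 1-(3,3-dimethyloxiran-2-yl)-2-[(1R,2R)-2-(hydroxymethyl)-1,3-dimethylcyclohex-3-en-1-yl]ethan-1-one (oxirane epimers) | OC[C@H]1C(C)=CCC[C@]1(C)CC(=O)C1OC1(C)C
F7 | step 14 | (1S,2R,4aR,8aR)-1-hydroxy-7-(2-hydroxypropan-2-yl)-1,4a-dimethyl-6-oxo-1,2,3,4,4a,5,6,8a-octahydronaphthalen-2-yl 2-(diphenoxyphosphoryl)propanoate | CC(C(=O)O[C@@H]1CC[C@]2(C)CC(=O)C(C(C)(C)O)=C[C@H]2[C@]1(C)O)P(=O)(Oc1ccccc1)Oc1ccccc1
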